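Assumption (chemistry): the target is taken as the E,E isomer drawn, which has no stereocentre. Compounds 1, 5 and 14 and the reagents named under the steps are taken as commercial.

Ring labels used throughout: ring A is the 2,4-dihydroxyphenyl ketone ring of the first chalcone and ring B its 4-hydroxyphenyl ring (C1 carries the propenone, C3 the biaryl bond, C4 the OH). Ring C is the 2,4-dihydroxyphenyl ketone ring of the second chalcone (C1 acyl, C2 OH, C3 H, C4 OH, C5 ring B, C6 H) and ring D its 4-hydroxyphenyl ring.

## The problem

Rhuschalcone VI (21) has no stereocentre; its only stereochemical elements are two E enones, so the difficulty is one of connectivity. It consists of two units of the same chalcone (isoliquiritigenin A4), joined by a single biaryl bond from C3 of ring B to C5 of ring C. Both carbons of this bond lie ortho to a phenolic oxygen and are therefore both nucleophilic positions. A direct ionic union is thus impossible, an oxidative union would have to choose among at least five equally activated positions, and a cross-coupling must first place halogen and metal on two fully oxygenated rings. Because the halves are so alike, the two aldol bonds must also be made without scrambling, since a biaryl carrying both an acetyl and a formyl group would condense with itself. The feature that opens another way is the substitution pattern of ring C: C2 and C4 carry oxygen, C1 the acyl group, C5 ring B, and C3 and C6 hydrogen. This is the pattern that a 1,1,3-trioxygenated butadiene (C2–C3–C4–C5, aryl on the terminus) and a terminal alkynyl ketone (C1 and C6) give on (4+2) cycloaddition and loss of methanol, so ring C can be built around a "biaryl" bond that starts as the ordinary aryl–CH2 bond of a phenylacetic ester. The groups to be respected are the enones (Michael acceptors, reducible), the 2-hydroxyaryl enones (cyclization to flavanones with acid, base or heat) and five oxidizable phenols, which rules out hydrogenolysis and nucleophilic dealkylation at the end.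

## Retrosynthesis

21 ⇒ 20. The four O–isopropyl bonds on rings A, B and D are cut. Isopropyl ethers are chosen over methyl or methoxymethyl ethers because they should survive Lewis-acid formylation, hydroxide and amide bases, yet fall to BCl3 at low temperature without reduction or nucleophiles. The two hydroxyl groups of ring C need no protection, because they are created free in the key step. The forward reaction must cleave four ethers without closing either 2-hydroxyaryl enone to a flavanone.

20 ⇒ 13 + 17. The C1–C2 and C5–C6 bonds of ring C are cut, not the biaryl bond. The other partitions of ring C would need an ynol ether with an acyl diene, or would put the aryl group on the alkyne carbon that ends between the two oxygens. Only this partition places both oxygens and the aryl group on a diene that derives from a β-keto ester, and the acyl group on a terminal alkyne. The gain is large: ring C, its two hydroxyl groups, the ketone of the second chalcone and the biaryl linkage all come from one reaction of two open-chain partners. The forward reaction must show one regiochemistry, react at the alkyne and not at the two styryl enones, and aromatize with OH (not OMe) at C2.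

13 ⇒ 11 ⇒ 8. The two O–Si bonds are cut, and then the bond between the acid carbonyl and a malonate carbon. The first chalcone is deliberately in place before the diene is made, so that only deprotection follows the key step. A free aldehyde could not be carried through enolate chemistry, and an acetal would cost two extra steps (that variant is kept as a fallback). The forward steps must homologate an arylacetic acid and form a silyl ketene acetal in the presence of an enone that has no acidic proton.

8 ⇒ 4 + 6. The Cα=Cβ bond of the first chalcone is cut (Claisen–Schmidt condensation). Aldehyde 4 cannot enolize, and its ester is hydrolysed first (carboxylate 7) so that the arylacetic methylene group is not acidic during the condensation.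

4 ⇒ 2 ⇒ 1 and 6 ⇒ 5. The C–CHO bond para to the ether oxygen is cut, then the O–alkyl bonds. The ortho relation between oxygen and the CH2 group, which becomes the ortho relation between the C4 oxygen of ring B and the biaryl bond, is bought with commercial 1. The formylation only has to find the free para position.

17 ⇒ 15 ⇒ 14. The acyl–alkyne bond is cut (ketone synthesis from an N-methoxy-N-methylamide) and then the C=C bond (Horner–Wadsworth–Emmons reaction). This gives the cross-conjugated enynone in two steps from a commercial aldehyde, with the E geometry set by the stabilized phosphonate.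

## Roads not taken

Alternative 1: cut the biaryl bond C3(ring B)–C5(ring C) and form it by Suzuki–Miyaura coupling of bromochalcone A1 with chalcone boronate A2 to give the hexakis(methoxymethyl) ether A3, followed by acid deprotection. This is the route most chemists would draw first, and it is sound. It needs a regioselective halogenation of an acylresorcinol (C5 against C3), a borylation, and a palladium coupling between two ortho-oxygenated carbons in the presence of two enones, where protodeboronation of the electron-rich ortho-alkoxy boronate competes. It also needs six protecting groups where the chosen plan needs four, and two separate chalcone syntheses before the union. The chosen plan uses no halogen, boron or palladium, fixes the position of the biaryl bond through a commercial ortho-substituted phenylacetate, and forms ring C together with its ketone.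

Alternative 2: cut the same bond and form it by oxidative dehydrodimerization of isoliquiritigenin A4 (one-electron oxidation to phenoxyl radicals and C–C coupling), as the biosynthesis presumably does. It would be one step, but A4 offers C3/C5 of ring B, C3 and C5 of ring A, the phenolic oxygens and, through the 4-hydroxystyryl system, the enone α-carbon as coupling sites. The wanted B-to-A linkage is one of many C–C and C–O dimers, and nothing in the substrate directs it. The phenols are also electron-poor (conjugated with carbonyl groups) and oxidize reluctantly, while 2-hydroxyaryl enones cyclize under oxidative conditions. The chosen plan replaces this selection problem with a regiospecific ring construction.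

Alternative 3: build ring C by a different annulation. Michael–Claisen condensation of arylacetone A5 with an acrylate would give 4-arylcyclohexane-1,3-dione A6, dehydrogenation would give arylresorcinol A7, and Friedel–Crafts cinnamoylation at C1 would follow. This also avoids a biaryl coupling, but the ring is formed at the wrong oxidation level and without the acyl group. A dehydrogenation and a Lewis-acid acylation then have to be carried out on a polyfunctional biaryl, with competition from C3 and from closure of the new hydroxychalcone to a flavanone or dihydrocoumarin. The cycloaddition of the chosen plan delivers the aromatic ring, both hydroxyl groups and the complete enone side chain in one operation.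

Key step: step 9

## Steps

Step 1
Reactants: 1 methyl 2-(2-hydroxyphenyl)acetate
Product: 2 methyl 2-(2-isopropoxyphenyl)acetate
Conditions: 2-bromopropane, K2CO3, DMF, 60 °C
Reagents that add atoms: 2-bromopropane, CC(C)Br
Why: Williamson ether synthesis on the phenoxide; the methyl ester is not touched by K2CO3 in DMF, and the secondary bromide needs only gentle heating.

Step 2
Reactants: 2 methyl 2-(2-isopropoxyphenyl)acetate
Product: 4 methyl 2-(5-formyl-2-isopropoxyphenyl)acetate, via α-chloro ether 3 (not isolated)
Conditions: Cl2CHOMe, TiCl4, CH2Cl2, −20 → 0 °C; then ice-water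
Reagents that add atoms: dichloromethyl methyl ether, COC(Cl)Cl; water, O
Why: Rieche formylation; the alkoxy group directs the chloro(methoxy)methyl cation to its free para position, the ortho position being screened by the isopropyl group, and the aqueous work-up hydrolyses 3 to the aldehyde. The low temperature is chosen to spare the isopropyl ether, which cannot chelate the Lewis acid to the new carbonyl group.

Step 3
Reactants: 5 1-(2,4-dihydroxyphenyl)ethan-1-one
Product: 6 1-(2,4-diisopropoxyphenyl)ethan-1-one
Conditions: 2-bromopropane, K2CO3, DMF, 80 °C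
Reagents that add atoms: 2-bromopropane, CC(C)Br
Why: Double Williamson ether synthesis; excess halide and heat are needed for the hydrogen-bonded 2-hydroxyl group.

Step 4
Reactants: 4 methyl 2-(5-formyl-2-isopropoxyphenyl)acetate; 6 1-(2,4-diisopropoxyphenyl)ethan-1-one
Product: 8 2-[5-[(1E)-3-(2,4-diisopropoxyphenyl)-3-oxoprop-1-en-1-yl]-2-isopropoxyphenyl]acetic acid, via potassium carboxylate 7 (not isolated)
Conditions: KOH, MeOH–H2O, rt; then 6, rt → 40 °C; then HCl (aq) to pH 3
Reagents that add atoms: potassium hydroxide, [K+].[OH-]
Why: Saponification first gives carboxylate 7, whose methylene group is no longer acidic, so only ketone 6 can enolize. Claisen–Schmidt condensation with the non-enolizable aldehyde then gives the enone, and E1cB dehydration under equilibrating conditions sets the E double bond.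

Step 5
Reactants: 8 2-[5-[(1E)-3-(2,4-diisopropoxyphenyl)-3-oxoprop-1-en-1-yl]-2-isopropoxyphenyl]acetic acid
Product: 11 methyl 4-[5-[(1E)-3-(2,4-diisopropoxyphenyl)-3-oxoprop-1-en-1-yl]-2-isopropoxyphenyl]-3-oxobutanoate, via acyl imidazole 9 (not isolated), via acylmalonic half ester 10 (not isolated)
Conditions: CDI, THF, rt; then MeO2CCH2CO2K, MgCl2, Et3N, MeCN, rt → 45 °C; then 1 M HCl
Reagents that add atoms: potassium methyl malonate, COC(=O)CC(=O)[O-].[K+]
Why: Masamune–Brooks two-carbon homologation: acyl imidazole 9 C-acylates the magnesium enolate of the malonate half ester, and 10 loses CO2 on acidic work-up. The conditions are close to neutral, so the chalcone enone and the ethers should not be affected.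

Step 6
Reactants: 11 methyl 4-[5-[(1E)-3-(2,4-diisopropoxyphenyl)-3-oxoprop-1-en-1-yl]-2-isopropoxyphenyl]-3-oxobutanoate
Product: 13 (2E)-1-(2,4-diisopropoxyphenyl)-3-[4-isopropoxy-3-[(1Z,3Z)-4-methoxy-2,4-bis(trimethylsilyloxy)buta-1,3-dien-1-yl]phenyl]prop-2-en-1-one, via silyl enol ether 12 (not isolated)
Conditions: Me3SiCl, Et3N, THF, rt; then LiN(SiMe3)2 added at −78 °C in the presence of excess Me3SiCl
Reagents that add atoms: chlorotrimethylsilane, C[Si](C)(C)Cl
Why: Stepwise double enol silylation as used for 1-alkoxy-1,3-bis(silyloxy)butadienes: the amine and chlorosilane silylate the ketone enol, then the benzylic, vinylogous γ-proton of 12 is removed by the non-nucleophilic amide and the dienolate is trapped on oxygen as it forms. The chalcone has no acidic proton, and in-situ trapping at −78 °C should keep the dienolate from adding to it. The Z geometry at the aryl-bearing double bond (aryl anti to the diene chain) is the usual kinetic outcome and is what the cycloaddition needs.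

Step 7
Reactants: 14 4-isopropoxybenzaldehyde
Product: 15 (2E)-3-(4-isopropoxyphenyl)-N-methoxy-N-methylprop-2-enamide
Conditions: (EtO)2P(O)CH2C(O)N(OMe)Me, NaH, THF, 0 °C → rt
Reagents that add atoms: diethyl (N-methoxy-N-methylcarbamoylmethyl)phosphonate, CCOP(=O)(CC(=O)N(C)OC)OCC
Why: Horner–Wadsworth–Emmons olefination with a stabilized phosphonate; reversible addition and syn elimination should give the E enamide.

Step 8
Reactants: 15 (2E)-3-(4-isopropoxyphenyl)-N-methoxy-N-methylprop-2-enamide
Product: 17 (1E)-1-(4-isopropoxyphenyl)pent-1-en-4-yn-3-one, via magnesium hemiaminal 16 (not isolated)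
Conditions: HC≡CMgBr, THF, −20 → 0 °C; then poured into cold 1 M HCl
Reagents that add atoms: ethynylmagnesium bromide, C#C[Mg]Br
Why: Weinreb ketone synthesis: chelate 16 holds the addition at the ketone level and 1,2-addition is preferred over attack on the enamide double bond. The inverse acidic quench protonates the released N,O-dimethylhydroxylamine before it can add to the ynone.

Step 9
Reactants: 13 (2E)-1-(2,4-diisopropoxyphenyl)-3-[4-isopropoxy-3-[(1Z,3Z)-4-methoxy-2,4-bis(trimethylsilyloxy)buta-1,3-dien-1-yl]phenyl]prop-2-en-1-one; 17 (1E)-1-(4-isopropoxyphenyl)pent-1-en-4-yn-3-one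
Product: 20 (2E)-1-[5-[5-[(1E)-3-(2,4-diisopropoxyphenyl)-3-oxoprop-1-en-1-yl]-2-isopropoxyphenyl]-2,4-dihydroxyphenyl]-3-(4-isopropoxyphenyl)prop-2-en-1-one, via cycloadduct 18 (not isolated), via bis-silyl ether 19 (not isolated)
Conditions: PhMe, rt → 60 °C; then 1 M HCl, THF, 0 °C
Reagents that add atoms: none
Why: Diels–Alder reaction of normal electron demand between an electron-rich 1-alkoxy-1,3-bis(silyloxy)butadiene and an alkynyl ketone, followed by aromatization; its closest known relatives are the cycloadditions of 1,1-dialkoxy-3-silyloxy- and 1-alkoxy-1,3-bis(silyloxy)butadienes with acetylenic ketones and esters, which give 4-acylresorcinols and resorcylates in one regiochemical sense. The aryl-bearing diene terminus of 13 (largest HOMO coefficient, future C5 of ring C) should bond to the unsubstituted β-carbon of ynone 17 (future C6) and the ketene-acetal carbon (future C2) to the α-carbon (future C1), whether the reaction is concerted and asynchronous or a Michael addition followed by closure of the allenolate on the oxocarbenium ion. Ring C is thus closed in an intermolecular (4+2) mode through the C5–C6 and C1–C2 bonds. Cycloadduct 18 has two sp3 carbons (C5 with H and aryl, C2 with OMe and OSiMe3) as a mixture of diastereomers, but 1,4-elimination of methanol across the ring removes both, so no stereocentre remains and none needs control; the two E enones are not touched. Dilute acid then cleaves the two aryl silyl ethers of 19, and because the mixed silyl methyl ketal at C2 collapses at the carbonyl level, C2 should end as the free, ketone-chelated OH and not as a methyl ether. Three selectivities are needed: regiochemistry, secured by the polarization of both partners and by the terminal alkyne, which offers an unhindered CH to the substituted diene terminus; chemoselectivity for the C≡C bond over the two β-aryl enone C=C bonds, secured by the much higher dienophilicity of an alkynyl ketone compared with electron-rich chalcone-type alkenes; and an accessible s-cis diene, secured by the Z geometry that places the aryl group outside.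

Step 10
Reactants: 20 (2E)-1-[5-[5-[(1E)-3-(2,4-diisopropoxyphenyl)-3-oxoprop-1-en-1-yl]-2-isopropoxyphenyl]-2,4-dihydroxyphenyl]-3-(4-isopropoxyphenyl)prop-2-en-1-one
Product: 21 rhuschalcone VI
Conditions: BCl3, CH2Cl2, −78 → 0 °C; then MeOH, aq. NaHCO3
Reagents that add atoms: none
Why: BCl3 cleaves isopropyl aryl ethers by coordination to oxygen and loss of the secondary alkyl group as 2-chloropropane at low temperature, a standard last step for polyphenols that ketones, enones and free phenols tolerate. The ortho-hydroxy ketones are held as boron chelates until the buffered work-up, which should keep the phenols from adding to the enones.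

## Compound list

1 | methyl 2-(2-hydroxyphenyl)acetate | COC(=O)Cc1ccccc1O | starting material
2 | methyl 2-(2-isopropoxyphenyl)acetate | COC(=O)Cc1ccccc1OC(C)C | intermediate
3 | methyl 2-[5-[chloro(methoxy)methyl]-2-isopropoxyphenyl]acetate (racemic α-chloro ether) | COC(=O)Cc1cc(C(Cl)OC)ccc1OC(C)C | intermediate
4 | methyl 2-(5-formyl-2-isopropoxyphenyl)acetate | COC(=O)Cc1cc(C=O)ccc1OC(C)C | intermediate
5 | 1-(2,4-dihydroxyphenyl)ethan-1-one | CC(=O)c1ccc(O)cc1O | starting material
6 | 1-(2,4-diisopropoxyphenyl)ethan-1-one | CC(=O)c1ccc(OC(C)C)cc1OC(C)C | intermediate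
7 | potassium 2-(5-formyl-2-isopropoxyphenyl)acetate | O=Cc1ccc(OC(C)C)c(CC(=O)[O-])c1.[K+] | intermediate
8 | 2-[5-[(1E)-3-(2,4-diisopropoxyphenyl)-3-oxoprop-1-en-1-yl]-2-isopropoxyphenyl]acetic acid | OC(=O)Cc1cc(/C=C/C(=O)c2ccc(OC(C)C)cc2OC(C)C)ccc1OC(C)C | intermediate
9 | (2E)-1-(2,4-diisopropoxyphenyl)-3-[3-[2-(imidazol-1-yl)-2-oxoethyl]-4-isopropoxyphenyl]prop-2-en-1-one (acyl imidazole of 8) | O=C(Cc1cc(/C=C/C(=O)c2ccc(OC(C)C)cc2OC(C)C)ccc1OC(C)C)n1ccnc1 | intermediate
10 | 4-[5-[(1E)-3-(2,4-diisopropoxyphenyl)-3-oxoprop-1-en-1-yl]-2-isopropoxyphenyl]-2-(methoxycarbonyl)-3-oxobutanoic acid (present as its magnesium chelate) | COC(=O)C(C(=O)O)C(=O)Cc1cc(/C=C/C(=O)c2ccc(OC(C)C)cc2OC(C)C)ccc1OC(C)C | intermediate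
11 | methyl 4-[5-[(1E)-3-(2,4-diisopropoxyphenyl)-3-oxoprop-1-en-1-yl]-2-isopropoxyphenyl]-3-oxobutanoate | COC(=O)CC(=O)Cc1cc(/C=C/C(=O)c2ccc(OC(C)C)cc2OC(C)C)ccc1OC(C)C | intermediate
12 | methyl (2Z)-4-[5-[(1E)-3-(2,4-diisopropoxyphenyl)-3-oxoprop-1-en-1-yl]-2-isopropoxyphenyl]-3-(trimethylsilyloxy)but-2-enoate (enol ether geometry of no consequence) | COC(=O)/C=C(\O[Si](C)(C)C)Cc1cc(/C=C/C(=O)c2ccc(OC(C)C)cc2OC(C)C)ccc1OC(C)C | intermediate
13 | (2E)-1-(2,4-diisopropoxyphenyl)-3-[4-isopropoxy-3-[(1Z,3Z)-4-methoxy-2,4-bis(trimethylsilyloxy)buta-1,3-dien-1-yl]phenyl]prop-2-en-1-one | CO/C(O[Si](C)(C)C)=C/C(O[Si](C)(C)C)=C/c1cc(/C=C/C(=O)c2ccc(OC(C)C)cc2OC(C)C)ccc1OC(C)C | intermediate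
14 | 4-isopropoxybenzaldehyde | CC(C)Oc1ccc(C=O)cc1 | starting material
15 | (2E)-3-(4-isopropoxyphenyl)-N-methoxy-N-methylprop-2-enamide | CON(C)C(=O)/C=C/c1ccc(OC(C)C)cc1 | intermediate
16 | bromomagnesium (1E)-1-(4-isopropoxyphenyl)-3-[methoxy(methyl)amino]pent-1-en-4-yn-3-olate | C#CC(O[Mg]Br)(/C=C/c1ccc(OC(C)C)cc1)N(C)OC | intermediate
17 | (1E)-1-(4-isopropoxyphenyl)pent-1-en-4-yn-3-one | C#CC(=O)/C=C/c1ccc(OC(C)C)cc1 | intermediate
18 | (2E)-1-[3-aryl-6-methoxy-4,6-bis(trimethylsilyloxy)cyclohexa-1,4-dien-1-yl]-3-(4-isopropoxyphenyl)prop-2-en-1-one, aryl being the ring B unit of 13; mixture of diastereomers at the two sp3 ring carbons | COC1(O[Si](C)(C)C)C=C(O[Si](C)(C)C)C(c2cc(/C=C/C(=O)c3ccc(OC(C)C)cc3OC(C)C)ccc2OC(C)C)C=C1C(=O)/C=C/c1ccc(OC(C)C)cc1 | intermediate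
19 | bis(trimethylsilyl) ether of 20 at the two ring C oxygens | O=C(/C=C/c1ccc(OC(C)C)cc1)c1cc(-c2cc(/C=C/C(=O)c3ccc(OC(C)C)cc3OC(C)C)ccc2OC(C)C)c(O[Si](C)(C)C)cc1O[Si](C)(C)C | intermediate
20 | (2E)-1-[5-[5-[(1E)-3-(2,4-diisopropoxyphenyl)-3-oxoprop-1-en-1-yl]-2-isopropoxyphenyl]-2,4-dihydroxyphenyl]-3-(4-isopropoxyphenyl)prop-2-en-1-one | O=C(/C=C/c1ccc(OC(C)C)cc1)c1cc(-c2cc(/C=C/C(=O)c3ccc(OC(C)C)cc3OC(C)C)ccc2OC(C)C)c(O)cc1O | intermediate
21 | rhuschalcone VI, (2E)-1-[5-[5-[(1E)-3-(2,4-dihydroxyphenyl)-3-oxoprop-1-en-1-yl]-2-hydroxyphenyl]-2,4-dihydroxyphenyl]-3-(4-hydroxyphenyl)prop-2-en-1-one | O=C(/C=C/c1ccc(O)c(-c2cc(C(=O)/C=C/c3ccc(O)cc3)c(O)cc2O)c1)c1ccc(O)cc1O | target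

## Step count and least certain steps

Total step count: 10 steps. Longest linear sequence: 7 steps (steps 1, 2, 4, 5, 6, 9 and 10).

**Step 9 (key step).** The most likely failure is a slow cycloaddition at the aryl-substituted, styrene-like diene terminus. Protodesilylation of the ketene acetal and oligomerization of the terminal ynone would then overtake ring formation. Bond formation at the central diene carbon, giving open-chain Michael adducts, is a lesser risk.

The fallback forms the biaryl bond by cross-coupling; it sets out from 6 and 14 and comes back to the route at 21: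
- 3-Bromo-4-hydroxybenzaldehyde would be O-alkylated with 2-bromopropane and K2CO3 to 3-bromo-4-isopropoxybenzaldehyde F1.
- F1 would be condensed with 6 (KOH, EtOH) to bromochalcone F2, which Miyaura borylation (B2pin2, Pd(dppf)Cl2, KOAc, dioxane) would turn into boronate F3.
- Bromination of 6 with N-bromosuccinimide at the position para to the 2-alkoxy group would give bromoketone F4, and Claisen–Schmidt condensation with 14 would give bromochalcone F5.
- Suzuki–Miyaura coupling of F3 with F5 (Pd(PPh3)4, K2CO3, dioxane–water) would give hexa-isopropyl ether F6, and BCl3 as in step 10 would give 21.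

**Step 6.** The most likely failure is conjugate addition of the lithium dienolate, or of the amide base, to the chalcone enone of another molecule before O-silylation, because the substrate carries a Michael acceptor next to a forming soft nucleophile.

The fallback keeps the aldehyde masked and makes the first chalcone last; it sets out from 4 and comes back at 20:
- 4 would be converted with HC(OMe)3 and a trace of pyridinium p-toluenesulfonate in MeOH into dimethyl acetal F7, and LiOH would give acid F8.
- Homologation as in step 5 (buffered work-up) would give β-keto ester F9, and double silylation (Me3SiCl, Et3N; then LiN(iPr)2, Me3SiCl) would give diene F10.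
- Cycloaddition with 17 and acidic work-up, which also unmasks the aldehyde, would give biaryl aldehyde F11.
- Claisen–Schmidt condensation of F11 with 6 (KOH, MeOH) would give 20.

**Step 2.** The most likely failure is Lewis-acid-induced loss of the isopropyl group during formylation, with some attack ortho to oxygen, because TiCl4 also activates secondary alkyl aryl ethers.

The fallback introduces the formyl group by halogenation and carbonylation; it sets out from 2 and comes back at 4. Para-bromination with N-bromosuccinimide in MeCN would give aryl bromide F12, and palladium-catalysed reductive carbonylation (CO/H2, Pd(OAc)2, di(1-adamantyl)-n-butylphosphine, TMEDA, toluene, 100 °C) would give 4.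

**Step 10.** The most likely failure is acid-promoted oxa-Michael closure of one or both 2-hydroxyaryl enones to flavanones during ether cleavage or work-up, together with slow cleavage of the ring A ether para to the ketone.

The fallback accepts the cyclization and reverses it; it sets out from 20 and comes back at 21. The cleavage would be driven to completion with BCl3 at rt, which would give the pentaphenol partly or wholly as flavanones such as bis-flavanone F13. Aqueous KOH at rt under argon would open the flavanones by E1cB elimination of the phenoxide to the chalcone phenolates, and acidification at 0 °C would give 21.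

## Further compounds

F1 | step 9 | 3-bromo-4-isopropoxybenzaldehyde | CC(C)Oc1ccc(C=O)cc1Br
F2 | step 9 | (2E)-3-(3-bromo-4-isopropoxyphenyl)-1-(2,4-diisopropoxyphenyl)prop-2-en-1-one | CC(C)Oc1ccc(C(=O)/C=C/c2ccc(OC(C)C)c(Br)c2)c(OC(C)C)c1
F3 | step 9 | (2E)-1-(2,4-diisopropoxyphenyl)-3-[4-isopropoxy-3-(4,4,5,5-tetramethyl-1,3,2-dioxaborolan-2-yl)phenyl]prop-2-en-1-one | CC(C)Oc1ccc(C(=O)/C=C/c2ccc(OC(C)C)c(B3OC(C)(C)C(C)(C)O3)c2)c(OC(C)C)c1
F4 | step 9 | 1-(5-bromo-2,4-diisopropoxyphenyl)ethan-1-one | CC(=O)c1cc(Br)c(OC(C)C)cc1OC(C)C
F5 | step 9 | (2E)-1-(5-bromo-2,4-diisopropoxyphenyl)-3-(4-isopropoxyphenyl)prop-2-en-1-one | CC(C)Oc1ccc(/C=C/C(=O)c2cc(Br)c(OC(C)C)cc2OC(C)C)cc1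
F6 | step 9 | hexa-O-isopropyl ether of 21 | CC(C)Oc1ccc(/C=C/C(=O)c2cc(-c3cc(/C=C/C(=O)c4ccc(OC(C)C)cc4OC(C)C)ccc3OC(C)C)c(OC(C)C)cc2OC(C)C)cc1
F7 | step 6 | methyl 2-[5-(dimethoxymethyl)-2-isopropoxyphenyl]acetate | COC(=O)Cc1cc(C(OC)OC)ccc1OC(C)C
F8 | step 6 | 2-[5-(dimethoxymethyl)-2-isopropoxyphenyl]acetic acid | OC(=O)Cc1cc(C(OC)OC)ccc1OC(C)C
F9 | step 6 | methyl 4-[5-(dimethoxymethyl)-2-isopropoxyphenyl]-3-oxobutanoate | COC(=O)CC(=O)Cc1cc(C(OC)OC)ccc1OC(C)C
F10 | step 6 | 4-(dimethoxymethyl)-1-isopropoxy-2-[(1Z,3Z)-4-methoxy-2,4-bis(trimethylsilyloxy)buta-1,3-dien-1-yl]benzene | CO/C(O[Si](C)(C)C)=C/C(O[Si](C)(C)C)=C/c1cc(C(OC)OC)ccc1OC(C)C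
F11 | step 6 | 3-[2,4-dihydroxy-5-[(2E)-3-(4-isopropoxyphenyl)prop-2-enoyl]phenyl]-4-isopropoxybenzaldehyde | O=Cc1ccc(OC(C)C)c(-c2cc(C(=O)/C=C/c3ccc(OC(C)C)cc3)c(O)cc2O)c1
F12 | step 2 | methyl 2-(5-bromo-2-isopropoxyphenyl)acetate | COC(=O)Cc1cc(Br)ccc1OC(C)C
F13 | step 10 | 7-hydroxy-2-[4-hydroxy-3-[7-hydroxy-2-(4-hydroxyphenyl)-4-oxochroman-6-yl]phenyl]chroman-4-one (bis-flavanone, mixture of diastereomers) | O=C1CC(c2ccc(O)c(-c3cc4c(cc3O)OC(c3ccc(O)cc3)CC4=O)c2)Oc2cc(O)ccc12
A1 | alternative 1 | (2E)-3-[3-bromo-4-(methoxymethoxy)phenyl]-1-[2,4-bis(methoxymethoxy)phenyl]prop-2-en-1-one | COCOc1ccc(C(=O)/C=C/c2ccc(OCOC)c(Br)c2)c(OCOC)c1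
A2 | alternative 1 | (2E)-1-[2,4-bis(methoxymethoxy)-5-(4,4,5,5-tetramethyl-1,3,2-dioxaborolan-2-yl)phenyl]-3-[4-(methoxymethoxy)phenyl]prop-2-en-1-one | COCOc1ccc(/C=C/C(=O)c2cc(B3OC(C)(C)C(C)(C)O3)c(OCOC)cc2OCOC)cc1
A3 | alternative 1 | hexakis(methoxymethyl) ether of 21 | COCOc1ccc(/C=C/C(=O)c2cc(-c3cc(/C=C/C(=O)c4ccc(OCOC)cc4OCOC)ccc3OCOC)c(OCOC)cc2OCOC)cc1
A4 | alternative 2 | isoliquiritigenin, (2E)-1-(2,4-dihydroxyphenyl)-3-(4-hydroxyphenyl)prop-2-en-1-one | O=C(/C=C/c1ccc(O)cc1)c1ccc(O)cc1O
A5 | alternative 3 | 1-[5-(dimethoxymethyl)-2-isopropoxyphenyl]propan-2-one | CC(=O)Cc1cc(C(OC)OC)ccc1OC(C)C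
A6 | alternative 3 | 4-[5-(dimethoxymethyl)-2-isopropoxyphenyl]cyclohexane-1,3-dione (racemic) | O=C1CC(=O)C(c2cc(C(OC)OC)ccc2OC(C)C)CC1
A7 | alternative 3 | 4-[5-(dimethoxymethyl)-2-isopropoxyphenyl]benzene-1,3-diol | Oc1ccc(-c2cc(C(OC)OC)ccc2OC(C)C)c(O)c1
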